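**Plan**

- Retrosynthesis: the four O–H bonds are cut back to O–CH3. The bridge is then cut at C5(aryl)–CH2, giving aryl bromide 12 and a 2-arylethyl-9-BBN that comes from styrene 14, itself made from 12. C5–Br goes back to C5–H of arene 10, and 10 goes back (C=O removal, two C–CH3 bonds, aryl–C bond) to 3-methylcyclopent-2-enone 1 and boronic acid 2.
- Enabling feature: in each benzene-1,2-diol ring the bridge carbon C5 is para to O–C2 and meta to both O–C1 and the cyclopentyl-bearing C3. It is the only ring carbon flanked by two C–H positions (C4, C6), so sterically governed C–H borylation marks exactly this carbon, and the coupling site is unhindered.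
- The target is C2-symmetric, so one monomer serves as both halves. Two copies of one electrophile (12) are joined through a two-carbon unit after the polarity of one copy is reversed (vinylation, then anti-Markovnikov hydroboration).
- Forward order: the cyclopentane ring is bought (1). Then come the aryl–C bond (step 1), the enone and gem-dimethyl carbon (steps 2–3), saturation and deoxygenation (steps 4–5), C–H borylation/bromination (step 6), vinylation (step 7), union (step 8) and fourfold O-demethylation (step 9).
- Stereochemistry: both (S) quaternary carbons come from one catalyst-controlled conjugate addition (step 1). The centre is never enolisable or cationic afterwards, and joining two copies of the same enantiomer diverts most residual minor enantiomer into the meso diastereomer.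

Key step: step 8

Remark: the CIP descriptor of the quaternary carbon changes (S, R, S) along the route only because substituent priorities change; the spatial arrangement is the same in every SMILES.
Assumption: the ligand antipode in step 1 is chosen on the accepted facial model of this catalyst class, in which the (S)-ligand gives (R)-3-aryl-3-methylcycloalkanones; if the sense proves opposite, the other antipode is used.
Remark: 12 should be brought to high enantiomeric purity before step 8 (preparative chiral chromatography if needed), because the meso dimer differs from the target only at remote stereocentres and would be hard to remove.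

**Route**

Step 1
Reactants: 1 3-methylcyclopent-2-en-1-one; 2 (2,3-dimethoxyphenyl)boronic acid
Product: 3 (3S)-3-(2,3-dimethoxyphenyl)-3-methylcyclopentan-1-one
Conditions: Pd(OCOCF3)2 (5 mol%), (R)-t-BuPyOx (6 mol%), NH4PF6 (30 mol%), H2O (5 equiv), ClCH2CH2Cl, 40 °C
Reagents that add atoms: none
Why: Palladium(II)/pyridine-oxazoline-catalysed asymmetric conjugate addition of an arylboronic acid to a β-substituted cyclic enone (aryl–Pd insertion, then protonolysis of the palladium enolate) should form the aryl–C3 bond, the tert-butyl group of the ligand differentiating the enone faces so that the quaternary centre is set as (S).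

Step 2
Reactants: 3 (3S)-3-(2,3-dimethoxyphenyl)-3-methylcyclopentan-1-one
Product: 5 (4R)-4-(2,3-dimethoxyphenyl)-4-methylcyclopent-2-en-1-one, via trimethylsilyl enol ether 4 (not isolated)
Conditions: LDA, Me3SiCl, THF, −78 °C; solvent exchange; Pd(OAc)2 (1.05 equiv), MeCN, rt
Reagents that add atoms: chlorotrimethylsilane, C[Si](C)(C)Cl (silicon and its methyl groups are in 4 only)
Why: Saegusa–Ito oxidation: kinetic deprotonation at C5 (the CH2 remote from the quaternary carbon) and O-silylation give 4, whose palladium(II) enolate undergoes β-hydride elimination; C3 carries no hydrogen, so only the C4–C5 enone can form and any C1–C2 enol ether should simply return 3 on work-up.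

Step 3
Reactants: 5 (4R)-4-(2,3-dimethoxyphenyl)-4-methylcyclopent-2-en-1-one
Product: 7 (4R)-4-(2,3-dimethoxyphenyl)-4,5,5-trimethylcyclopent-2-en-1-one, via monomethyl enone 6 (not isolated)
Conditions: NaH (3 equiv), MeI (6 equiv), DME, 0 °C → rt
Reagents that add atoms: iodomethane, CI
Why: Exhaustive α′-alkylation of an enone enolate: C4 is quaternary, so C5 is the only acidic position and both methyl groups must enter there, building the gem-dimethyl carbon next to the stereocentre without a regiochemical choice.

Step 4
Reactants: 7 (4R)-4-(2,3-dimethoxyphenyl)-4,5,5-trimethylcyclopent-2-en-1-one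
Product: 8 (3R)-3-(2,3-dimethoxyphenyl)-2,2,3-trimethylcyclopentan-1-one
Conditions: H2 (1 atm), 10% Pd/C, EtOAc, rt
Reagents that add atoms: none
Why: Heterogeneous catalytic hydrogenation should saturate the disubstituted enone C=C selectively; the hindered ketone, the arene and the aryl methyl ethers are not reduced under these conditions and no stereocentre is created.

Step 5
Reactants: 8 (3R)-3-(2,3-dimethoxyphenyl)-2,2,3-trimethylcyclopentan-1-one
Product: 10 1,2-dimethoxy-3-[(1S)-1,2,2-trimethylcyclopentyl]benzene, via hydrazone 9 (not isolated)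
Conditions: N2H4·H2O, KOH, diethylene glycol, 130 °C, then 200–210 °C with removal of water
Reagents that add atoms: hydrazine (as hydrate), NN (its nitrogen atoms are in 9 only)
Why: Wolff–Kishner reduction (Huang-Minlon variant) converts C=O into CH2 through hydrazone 9 and loss of N2; the stereocentre is not α to the carbonyl, and no cation arises next to the aryl-bearing carbon, where a 1,2-aryl shift could otherwise racemise it.

Step 6
Reactants: 10 1,2-dimethoxy-3-[(1S)-1,2,2-trimethylcyclopentyl]benzene
Product: 12 5-bromo-1,2-dimethoxy-3-[(1S)-1,2,2-trimethylcyclopentyl]benzene, via pinacol boronate 11 (not isolated)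
Conditions: [Ir(OMe)(cod)]2 (1.5 mol%), 4,4′-di-tert-butyl-2,2′-bipyridine (3 mol%), B2pin2 (1.0 equiv), THF, 80 °C; evaporate; CuBr2 (3 equiv), MeOH/H2O 1:1, 80 °C
Reagents that add atoms: bis(pinacolato)diboron, CC1(C)OB(OC1(C)C)B1OC(C)(C)C(C)(C)O1 (boryl group in 11 only); copper(II) bromide, Br[Cu]Br
Why: Iridium-catalysed aromatic C–H borylation is governed by sterics and should occur only at C5–H (C4–H lies next to the quaternary cyclopentyl carbon, C6–H next to a methoxy group), and copper(II)-mediated ipso-bromodeboronation of crude 11 then gives the bromide in the same flask.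

Step 7
Reactants: 12 5-bromo-1,2-dimethoxy-3-[(1S)-1,2,2-trimethylcyclopentyl]benzene; 13 4,4,5,5-tetramethyl-2-vinyl-1,3,2-dioxaborolane
Product: 14 5-ethenyl-1,2-dimethoxy-3-[(1S)-1,2,2-trimethylcyclopentyl]benzene
Conditions: PdCl2(dppf) (3 mol%), K2CO3, 1,4-dioxane/H2O, 85 °C
Reagents that add atoms: none
Why: Suzuki–Miyaura coupling of an unhindered aryl bromide with a vinylboronate should install the two bridge carbons on one copy of the monomer.

Step 8
Reactants: 14 5-ethenyl-1,2-dimethoxy-3-[(1S)-1,2,2-trimethylcyclopentyl]benzene; 12 5-bromo-1,2-dimethoxy-3-[(1S)-1,2,2-trimethylcyclopentyl]benzene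
Product: 16 1,1′-(ethane-1,2-diyl)bis{3,4-dimethoxy-5-[(1S)-1,2,2-trimethylcyclopentyl]benzene}, via alkylborane 15 (not isolated)
Conditions: 9-BBN-H (1.1 equiv), THF, 0 °C → rt; then 12 (0.95 equiv), PdCl2(dppf) (3 mol%), 3 M aq NaOH, THF, 65 °C
Reagents that add atoms: 9-borabicyclo[3.3.1]nonane, [H]B1C2CCCC1CCC2 (boron and its ring are in 15 only)
Why: 9-BBN adds syn across the vinyl group of 14 with boron on the terminal carbon to give the primary alkylborane 15; hydroxide converts it into a borate, Pd(0)/dppf inserts into the C5–Br bond of 12, the primary alkyl group is transferred to palladium and reductive elimination forms the C5(aryl)–CH2 bond. The closest known reaction type is the hydroboration/B-alkyl Suzuki–Miyaura coupling of terminal alkenes with aryl bromides. No ring is closed and no stereocentre is made; the two quaternary (S) carbons are remote from the reacting atoms and untouched. The step needs terminal-selective hydroboration (secured by the bulk of 9-BBN and the absence of ortho substituents next to the vinyl group), reductive elimination faster than β-hydride elimination of the 2-arylethyl–palladium species (secured by the wide-bite-angle dppf ligand) and an accessible C–Br bond (C5 is flanked only by C4–H and C6–H). Because both partners derive from 12, the product should be the C2-symmetric (S,S) dimer, and the four methyl ethers are inert to the basic medium.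

Step 9
Reactants: 16 1,1′-(ethane-1,2-diyl)bis{3,4-dimethoxy-5-[(1S)-1,2,2-trimethylcyclopentyl]benzene}
Product: 17 5,5′-(ethane-1,2-diyl)bis{3-[(1S)-1,2,2-trimethylcyclopentyl]benzene-1,2-diol}
Conditions: BBr3 (8 equiv), CH2Cl2, −78 °C → rt; H2O quench; work-up under argon
Reagents that add atoms: none
Why: Lewis-acid ether cleavage: BBr3 coordinates each methoxy oxygen and bromide removes the methyl group by SN2, the aryl borates being hydrolysed on work-up; the all-carbon quaternary centres and the saturated bridge are inert, and the air-sensitive bis-catechol is kept under argon.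

**Compound list**

1 | 3-methylcyclopent-2-en-1-one | CC1=CC(=O)CC1 | starting material
2 | (2,3-dimethoxyphenyl)boronic acid | COc1cccc(B(O)O)c1OC | starting material
3 | (3S)-3-(2,3-dimethoxyphenyl)-3-methylcyclopentan-1-one | O=C1CC[C@](C)(c2cccc(OC)c2OC)C1 | intermediate
4 | {[(4S)-4-(2,3-dimethoxyphenyl)-4-methylcyclopent-1-en-1-yl]oxy}trimethylsilane | C[Si](C)(C)OC1=CC[C@](C)(c2cccc(OC)c2OC)C1 | intermediate
5 | (4R)-4-(2,3-dimethoxyphenyl)-4-methylcyclopent-2-en-1-one | O=C1C=C[C@](C)(c2cccc(OC)c2OC)C1 | intermediate
6 | (4S)-4-(2,3-dimethoxyphenyl)-4,5-dimethylcyclopent-2-en-1-one (both C5 epimers) | CC1C(=O)C=C[C@]1(C)c1cccc(OC)c1OC | intermediate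
7 | (4R)-4-(2,3-dimethoxyphenyl)-4,5,5-trimethylcyclopent-2-en-1-one | CC1(C)C(=O)C=C[C@]1(C)c1cccc(OC)c1OC | intermediate
8 | (3R)-3-(2,3-dimethoxyphenyl)-2,2,3-trimethylcyclopentan-1-one | CC1(C)C(=O)CC[C@]1(C)c1cccc(OC)c1OC | intermediate
9 | hydrazone of 8, [(3S)-3-(2,3-dimethoxyphenyl)-2,2,3-trimethylcyclopentylidene]hydrazine | CC1(C)C(=NN)CC[C@]1(C)c1cccc(OC)c1OC | intermediate
10 | 1,2-dimethoxy-3-[(1S)-1,2,2-trimethylcyclopentyl]benzene | CC1(C)CCC[C@]1(C)c1cccc(OC)c1OC | intermediate
11 | 2-{3,4-dimethoxy-5-[(1S)-1,2,2-trimethylcyclopentyl]phenyl}-4,4,5,5-tetramethyl-1,3,2-dioxaborolane | CC1(C)CCC[C@]1(C)c1cc(B2OC(C)(C)C(C)(C)O2)cc(OC)c1OC | intermediate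
12 | 5-bromo-1,2-dimethoxy-3-[(1S)-1,2,2-trimethylcyclopentyl]benzene | CC1(C)CCC[C@]1(C)c1cc(Br)cc(OC)c1OC | intermediate
13 | 4,4,5,5-tetramethyl-2-vinyl-1,3,2-dioxaborolane | C=CB1OC(C)(C)C(C)(C)O1 | starting material
14 | 5-ethenyl-1,2-dimethoxy-3-[(1S)-1,2,2-trimethylcyclopentyl]benzene | CC1(C)CCC[C@]1(C)c1cc(C=C)cc(OC)c1OC | intermediate
15 | 9-(2-{3,4-dimethoxy-5-[(1S)-1,2,2-trimethylcyclopentyl]phenyl}ethyl)-9-borabicyclo[3.3.1]nonane | CC1(C)CCC[C@]1(C)c1cc(CCB2C3CCCC2CCC3)cc(OC)c1OC | intermediate
16 | 1,1′-(ethane-1,2-diyl)bis{3,4-dimethoxy-5-[(1S)-1,2,2-trimethylcyclopentyl]benzene} | CC1(C)CCC[C@]1(C)c1cc(CCc2cc(OC)c(OC)c([C@@]3(C)CCCC3(C)C)c2)cc(OC)c1OC | intermediate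
17 | 5,5′-(ethane-1,2-diyl)bis{3-[(1S)-1,2,2-trimethylcyclopentyl]benzene-1,2-diol} | CC1(C)CCC[C@]1(C)c1cc(CCc2cc(O)c(O)c([C@@]3(C)CCCC3(C)C)c2)cc(O)c1O | target

**Summary**

Total step count: 9.
Longest linear sequence: 9 steps (steps 1–9; bromide 12 enters at steps 7 and 8).

**Steps most likely to fail**

1. Step 1. Protodeboronation of the ortho-methoxy boronic acid in the wet medium may outrun transmetalation, and the ortho substituent may erode facial discrimination. The fallback sets out from 1 and delivers the aryl group as an aprotic aryl–aluminium nucleophile under copper catalysis instead of a boronic acid under palladium(II). 1,2-Dimethoxybenzene is lithiated at C3 (n-BuLi, TMEDA, Et2O, 0 °C → rt) to (2,3-dimethoxyphenyl)lithium F1, which is transmetalated with Me2AlCl to (2,3-dimethoxyphenyl)dimethylaluminium F2. Copper-catalysed asymmetric conjugate addition of F2 to 1 (Cu(OTf)2, chiral N-heterocyclic carbene ligand, THF, −50 °C), with selective transfer of the aryl group, should give 3 after aqueous work-up, where the route is rejoined.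

2. Step 3. The second C-methylation must build a quaternary carbon next to an existing one and may stall, with O-methylation of the cross-conjugated dienolate or base-induced Michael oligomerisation of the enone taking over. The fallback sets out from 3 and avoids the enone altogether by alkylating the saturated ketone with its unhindered α-position blocked. Formylation (HCO2Et, NaH, THF) should give (4S)-4-(2,3-dimethoxyphenyl)-2-(hydroxymethylidene)-4-methylcyclopentan-1-one F3. Condensation with n-BuSH (TsOH cat., toluene, reflux, water removal) should give (4S)-2-[(butylsulfanyl)methylidene]-4-(2,3-dimethoxyphenyl)-4-methylcyclopentan-1-one F4. Double methylation at the only remaining α-carbon (KOt-Bu, MeI, t-BuOH/THF) should give (3R)-5-[(butylsulfanyl)methylidene]-3-(2,3-dimethoxyphenyl)-2,2,3-trimethylcyclopentan-1-one F5. Removal of the blocking group (KOH, aqueous diethylene glycol, reflux) returns to 8, so steps 2–4 are bypassed.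

3. Step 6. The electron-rich ring may suffer protodeboronation or further electrophilic bromination during the copper(II) stage, and minor borylation next to the methoxy group would carry through as an isomeric bromide. The fallback sets out from 10, runs the borylation alone and isolates boronate 11, which is then used as the nucleophile in a two-directional union with a C2 bis-electrophile. Twofold Suzuki–Miyaura coupling of 11 (2 equiv) with (E)-1,2-dichloroethene (Pd(OAc)2/SPhos, K3PO4, THF/H2O, 60 °C) should pass through 5-[(E)-2-chloroethenyl]-1,2-dimethoxy-3-[(1S)-1,2,2-trimethylcyclopentyl]benzene F6 and give (E)-1,2-bis{3,4-dimethoxy-5-[(1S)-1,2,2-trimethylcyclopentyl]phenyl}ethene F7. Hydrogenation (H2, Pd/C, EtOAc) then returns to 16, bypassing 12, 14 and 15.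

Further compounds
F1 | step 1 | (2,3-dimethoxyphenyl)lithium | [Li]c1cccc(OC)c1OC
F2 | step 1 | (2,3-dimethoxyphenyl)dimethylaluminium | C[Al](C)c1cccc(OC)c1OC
F3 | step 3 | (4S)-4-(2,3-dimethoxyphenyl)-2-(hydroxymethylidene)-4-methylcyclopentan-1-one | O=C1C(=CO)C[C@](C)(c2cccc(OC)c2OC)C1
F4 | step 3 | (4S)-2-[(butylsulfanyl)methylidene]-4-(2,3-dimethoxyphenyl)-4-methylcyclopentan-1-one | O=C1C(=CSCCCC)C[C@](C)(c2cccc(OC)c2OC)C1
F5 | step 3 | (3R)-5-[(butylsulfanyl)methylidene]-3-(2,3-dimethoxyphenyl)-2,2,3-trimethylcyclopentan-1-one | O=C1C(=CSCCCC)C[C@](C)(c2cccc(OC)c2OC)C1(C)C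
F6 | step 6 | 5-[(E)-2-chloroethenyl]-1,2-dimethoxy-3-[(1S)-1,2,2-trimethylcyclopentyl]benzene | CC1(C)CCC[C@]1(C)c1cc(/C=C/Cl)cc(OC)c1OC
F7 | step 6 | (E)-1,2-bis{3,4-dimethoxy-5-[(1S)-1,2,2-trimethylcyclopentyl]phenyl}ethene | CC1(C)CCC[C@]1(C)c1cc(/C=C/c2cc(OC)c(OC)c([C@@]3(C)CCCC3(C)C)c2)cc(OC)c1OC
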